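**Strategy.** Numbering: ring C1 (C=O), C2=C3, C4 (OMe), C5, C6 (quaternary); side chain C7 (CHMe), C8 (aryl C=O). On the cyclohexenone ring, C6 carries an allyl group and the arm C5H2–C4H(O). These are two identical CH2–CH units, so C6 is traced back to a non-stereogenic diallyl carbon. The precursor is a 2,2-diallyl acid whose only stereocentre is C7 and whose C8 is a tert-butyl ester. One catalyst-controlled iodolactonisation joins the C1 carboxyl oxygen to C4 and iodine to C3, closes a γ-lactone (O, C1, C6, C5, C4), and sets C4 and C6 together. C2 then enters from thioanisole, a sulfoxide Dieckmann closure makes C1–C2, and the aryl ketone comes last.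

Key step: step 5

**Stereochemical bookkeeping.** The target is (4S,6S,7R), with C4–OMe and the C7 branch on the same face of the carbocycle. On the iodolactone this corresponds to CH2I cis to the free allyl group and trans to the C7 branch. Every later step keeps the C4–O bond.

**Design points.**
- (a) Step 5 is run under kinetic conditions with N-iodosuccinimide. On a γ-lactone the bulkier α- and γ-substituents prefer to be cis, so equilibration would favour CH2I next to the C7 branch, which is the wrong C4/C6 relation. The HI of an iodine-only protocol would also endanger the tert-butyl ester.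
- (b) A C4 alkoxide γ to a C1 ester closes the lactone again at once. The route therefore accepts the relactonised sulfide after the epoxide opening and methylates C4–O only while C1 is a carboxylate (step 8).
- (c) Aryllithium or arylmagnesium reagents would attack the enone, so the C8 ketone is made last by palladium-catalysed acylation of an arylzinc reagent.
- (d) The tert-butyl ester stays at C8. It is the poorest internal nucleophile in step 5, resists the nucleophiles of steps 6 to 10, shields C7–H, and leaves with acid.

**Assumption.** The catalyst antipode that gives 7 is taken to be the matched partner of (R)-C7 for reaction of the pro-S allyl group.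

Step 1
Reactants: 1 (R)-2-methylsuccinic acid 4-methyl ester; 2 allyl bromide
Product: 3 (2R)-3-(methoxycarbonyl)-2-methylhex-5-enoic acid (epimer mixture at C6)
Conditions: LDA (2.2 equiv), THF, −78 °C; 2 (1.1 equiv), −78 to −20 °C; 1 M HCl
Reagents that add atoms: none
Why: Allylation of the carboxylate/ester-enolate dianion, in which the second equivalent of base removes a proton of the CH2 next to the ester, the carboxylate keeps C7–H non-acidic so that C7 holds, and the configuration of the new centre does not matter because step 2 erases it.

Step 2
Reactants: 3 (2R)-3-(methoxycarbonyl)-2-methylhex-5-enoic acid; 2 allyl bromide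
Product: 4 (2R)-3-allyl-3-(methoxycarbonyl)-2-methylhex-5-enoic acid
Conditions: LDA (2.3 equiv), THF/DMPU, −78 to −20 °C; 2 (1.5 equiv), −78 °C to rt; 1 M HCl
Reagents that add atoms: none
Why: A second dianion (ester enolate) allylation, in which the small and reactive allylic halide tolerates the crowded nucleophile, both epimers of 3 converge because C6 now bears two identical groups, and C7 is again protected by the neighbouring carboxylate.

Step 3
Reactants: 4 (2R)-3-allyl-3-(methoxycarbonyl)-2-methylhex-5-enoic acid
Product: 5 1-tert-butyl 4-methyl (2R)-3,3-diallyl-2-methylbutanedioate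
Conditions: tert-butyl 2,2,2-trichloroacetimidate (2 equiv), BF3·OEt2 (5 mol%), cyclohexane/CH2Cl2 2:1, rt
Reagents that add atoms: tert-butyl 2,2,2-trichloroacetimidate, CC(C)(C)OC(=N)C(Cl)(Cl)Cl
Why: Imidate esterification alkylates the carboxyl oxygen with a tert-butyl cation donor, so it needs neither attack at the crowded C8 carbonyl nor any base, and C7 cannot epimerise.

Step 4
Reactants: 5 1-tert-butyl 4-methyl (2R)-3,3-diallyl-2-methylbutanedioate
Product: 6 (3R)-2,2-diallyl-4-tert-butoxy-3-methyl-4-oxobutanoic acid (2,2-diallyl-3-methylbutanedioic acid 4-tert-butyl ester)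
Conditions: EtSNa (4 equiv), DMF, 70 °C; cold 1 M HCl
Reagents that add atoms: none
Why: In this SN2 dealkylation the thiolate attacks the methyl carbon and not the neopentyl-type C1 carbonyl, so crowding is irrelevant, the tert-butyl ester cannot react this way, and the thiolate is too weak a base to enolise C7.

Step 5
Reactants: 6 (3R)-2,2-diallyl-4-tert-butoxy-3-methyl-4-oxobutanoic acid
Product: 7 tert-butyl (2R)-2-[(3S,5S)-3-allyl-5-(iodomethyl)-2-oxotetrahydrofuran-3-yl]propanoate (iodolactone)
Conditions: N-iodosuccinimide (1.05 equiv), 2'-[(phenylselanyl)methyl]-1,1'-binaphthalen-2-ol (10 mol%, antipode chosen for the drawn configuration of 7), toluene/CH2Cl2 3:1, −60 °C, dark; aq. Na2S2O3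
Reagents that add atoms: N-iodosuccinimide, O=C1CCC(=O)N1I
Why: The selenide of the catalyst takes I+ from N-iodosuccinimide while its phenol hydrogen-bonds the C1 carboxyl group, so iodonium formation on one allyl group and anti attack of the carboxyl oxygen on its inner carbon C4 occur inside one chiral assembly; succinimide takes up the proton and, with no HI present, the addition is not reversed. The closest known reaction type is the catalytic enantioselective desymmetrising halolactonisation of α,α-diallyl carboxylic acids. The γ-lactone (O, C1, C6, C5, C4) closes in the 5-exo mode, preferred over 6-endo because the inner carbon of a terminal alkene bears the positive charge and because quaternary C6 exerts a Thorpe–Ingold effect. C6 is set by the choice of the pro-S allyl group, controlled by the catalyst acting together with the fixed (R)-C7 centre that makes the two allyl groups diastereotopic, and C4 is set by the alkene face reached by the catalyst-bound iodine, oxygen adding to the opposite face. The step needs one of four diastereomers (CH2I cis to the remaining allyl group), a single cyclisation, and attack by C1 rather than C8: the one free carboxyl group, the poorly nucleophilic tert-butyl ester (which could only close a six-membered ring) and one equivalent of iodinating agent secure the last two, and since C7 is enantiopure every stereochemical error gives a separable diastereomer and never the enantiomer. Kinetic control is essential, because the bulkier α- and γ-substituents of a γ-lactone prefer to be cis, which would put CH2I next to the C7 branch.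

Step 6
Reactants: 7 tert-butyl (2R)-2-[(3S,5S)-3-allyl-5-(iodomethyl)-2-oxotetrahydrofuran-3-yl]propanoate
Product: 9 1-tert-butyl 4-methyl (2R,3S)-3-allyl-2-methyl-3-{[(2S)-oxiran-2-yl]methyl}butanedioate (epoxy diester), via iodohydrin diester 8 (not isolated)
Conditions: NaOMe (1.1 equiv), MeOH, 0 °C to rt
Reagents that add atoms: sodium methoxide, [Na+].[O-]C
Why: Methanolysis of the strained lactone frees the C4 alkoxide, which displaces the neighbouring iodide in an irreversible intramolecular Williamson reaction, and because the C4–O bond is never broken C4 keeps its configuration.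

Step 7
Reactants: 9 epoxy diester; 10 thioanisole
Product: 13 tert-butyl (2R)-2-{(3S,5S)-3-allyl-2-oxo-5-[2-(phenylthio)ethyl]tetrahydrofuran-3-yl}propanoate (lactone sulfide), via (phenylthio)methyllithium 11 (not isolated), via hydroxy diester 12 (not isolated)
Conditions: 10, nBuLi, THF, 0 °C to rt; −78 °C, BF3·OEt2 (1.5 equiv), then 9; sat. aq. NaHCO3; pyridinium 4-toluenesulfonate (cat.), toluene, 50 °C
Reagents that add atoms: n-butyllithium, [Li]CCCC (Li of 11 only)
Why: The BF3-assisted SN2 opening of a terminal epoxide by a sulfur-stabilised organolithium at unsubstituted C3 is complete at −78 °C, where neither hindered ester reacts and the O–BF3 adduct cannot lactonise while organolithium is present, and the freed γ-hydroxy ester then closes to one defined lactone by Thorpe–Ingold-assisted transesterification with the C4–O bond untouched.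

Step 8
Reactants: 13 lactone sulfide
Product: 15 1-tert-butyl 4-methyl (2R,3S)-3-allyl-3-[(2S)-2-methoxy-4-(phenylthio)butyl]-2-methylbutanedioate (methoxy diester), via lithium hydroxy carboxylate 14 (not isolated)
Conditions: LiOH·H2O (3 equiv), THF/MeOH/H2O, rt; evaporate, toluene azeotrope; NaH (3 equiv), DMF, 0 °C; MeI (1.1 equiv), 0 °C, then MeI (5 equiv), rt
Reagents that add atoms: lithium hydroxide, [Li+].[OH-]; iodomethane, CI
Why: Saponification parks C1 as a carboxylate that cannot acylate the C4 alkoxide, so Williamson methylation of the far more nucleophilic alkoxide with the first portion of MeI precedes esterification of the carboxylate with the second, and C4 is retained because only the O–H bond reacts.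

Step 9
Reactants: 15 methoxy diester
Product: 16 1-tert-butyl 4-methyl (2R,3S)-3-allyl-3-[(2S)-2-methoxy-4-(phenylsulfinyl)butyl]-2-methylbutanedioate (epimer mixture at sulfur)
Conditions: 3-chloroperoxybenzoic acid (1.0 equiv), CH2Cl2, −78 °C
Reagents that add atoms: 3-chloroperoxybenzoic acid, O=C(OO)c1cccc(Cl)c1
Why: Chemoselective sulfide oxidation works because sulfur is far more nucleophilic than a terminal alkene at this temperature, and the new sulfur stereocentre is irrelevant because it is lost in step 10.

Step 10
Reactants: 16 sulfoxide diester
Product: 18 tert-butyl (2R)-2-[(1S,5S)-1-allyl-5-methoxy-2-oxocyclohex-3-en-1-yl]propanoate (enone ester), via keto sulfoxide 17 (not isolated)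
Conditions: LDA (2.2 equiv), THF, −78 to 0 °C; AcOH; toluene, CaCO3, 80 °C
Reagents that add atoms: none
Why: The rapidly formed α-sulfinyl carbanion at C2 acylates itself on the C1 methyl ester in a Dieckmann-type six-membered closure (the seven-membered alternative at the tert-butyl ester and the kinetically shielded C7–H do not compete), and thermal syn elimination of the β-keto sulfoxide can only run towards C3, giving the C2=C3 enone.

Step 11
Reactants: 18 enone ester
Product: 19 (2R)-2-[(1S,5S)-1-allyl-5-methoxy-2-oxocyclohex-3-en-1-yl]propanoic acid
Conditions: CF3CO2H/CH2Cl2 1:4, 0 °C to rt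
Reagents that add atoms: none
Why: Acidolysis of the tert-butyl ester by loss of the tert-butyl cation needs no attack at crowded C8 and no base, so the enone, the allyl group, the C4 ether and C7 are left alone.

Step 12
Reactants: 19 enone acid; 20 4-bromo-1,2-dimethoxybenzene
Product: 24 (4S,6S)-6-allyl-6-[(2R)-1-(3,4-dimethoxyphenyl)-1-oxopropan-2-yl]-4-methoxycyclohex-2-en-1-one (target), via acid chloride 21 (not isolated), via 3,4-dimethoxyphenyllithium 22 (not isolated), via arylzinc chloride 23 (not isolated)
Conditions: 19, 1-chloro-N,N,2-trimethylprop-1-en-1-amine (1.2 equiv), CH2Cl2, 0 °C to rt, concentrate; separately 20, nBuLi, THF, −78 °C, then ZnCl2 (1.1 equiv), to 0 °C; combine, Pd(PPh3)4 (5 mol%), THF, 0 °C to rt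
Reagents that add atoms: 1-chloro-N,N,2-trimethylprop-1-en-1-amine, CC(C)=C(Cl)N(C)C (Cl of 21 only); n-butyllithium, [Li]CCCC (Li of 22 only); zinc dichloride, Cl[Zn]Cl (ZnCl of 23 only)
Why: In this Negishi-type acylation zerovalent palladium inserts into the C8–Cl bond and the arylzinc reagent, too mild to add to the enone or to enolise C7, transfers the aryl group, while the neutral chloroenamine makes the acid chloride without HCl or amine base, so no ketene forms and C7 holds.

**Compound list**
1 | (R)-2-methylsuccinic acid 4-methyl ester | COC(=O)C[C@@H](C)C(=O)O | starting material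
2 | allyl bromide | C=CCBr | starting material
3 | (2R)-3-(methoxycarbonyl)-2-methylhex-5-enoic acid (epimer mixture at C6) | C=CCC(C(=O)OC)[C@@H](C)C(=O)O | intermediate
4 | (2R)-3-allyl-3-(methoxycarbonyl)-2-methylhex-5-enoic acid | C=CCC(CC=C)(C(=O)OC)[C@@H](C)C(=O)O | intermediate
5 | 1-tert-butyl 4-methyl (2R)-3,3-diallyl-2-methylbutanedioate | C=CCC(CC=C)(C(=O)OC)[C@@H](C)C(=O)OC(C)(C)C | intermediate
6 | (3R)-2,2-diallyl-4-tert-butoxy-3-methyl-4-oxobutanoic acid | C=CCC(CC=C)([C@@H](C)C(=O)OC(C)(C)C)C(=O)O | intermediate
7 | tert-butyl (2R)-2-[(3S,5S)-3-allyl-5-(iodomethyl)-2-oxotetrahydrofuran-3-yl]propanoate | C=CC[C@@]1([C@@H](C)C(=O)OC(C)(C)C)C[C@@H](CI)OC1=O | intermediate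
8 | 1-tert-butyl 4-methyl (2R,3S)-3-allyl-3-[(2S)-2-hydroxy-3-iodopropyl]-2-methylbutanedioate | C=CC[C@@](C[C@@H](CI)O)(C(=O)OC)[C@@H](C)C(=O)OC(C)(C)C | intermediate
9 | 1-tert-butyl 4-methyl (2R,3S)-3-allyl-2-methyl-3-{[(2S)-oxiran-2-yl]methyl}butanedioate | C=CC[C@@](C[C@H]1CO1)(C(=O)OC)[C@@H](C)C(=O)OC(C)(C)C | intermediate
10 | thioanisole | CSc1ccccc1 | starting material
11 | (phenylthio)methyllithium | [Li]CSc1ccccc1 | intermediate
12 | 1-tert-butyl 4-methyl (2R,3S)-3-allyl-3-[(2S)-2-hydroxy-4-(phenylthio)butyl]-2-methylbutanedioate | C=CC[C@@](C[C@@H](CCSc1ccccc1)O)(C(=O)OC)[C@@H](C)C(=O)OC(C)(C)C | intermediate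
13 | tert-butyl (2R)-2-{(3S,5S)-3-allyl-2-oxo-5-[2-(phenylthio)ethyl]tetrahydrofuran-3-yl}propanoate | C=CC[C@@]1([C@@H](C)C(=O)OC(C)(C)C)C[C@@H](CCSc2ccccc2)OC1=O | intermediate
14 | lithium (2S,4S)-2-allyl-2-[(2R)-1-tert-butoxy-1-oxopropan-2-yl]-4-hydroxy-6-(phenylthio)hexanoate | C=CC[C@@](C[C@@H](CCSc1ccccc1)O)(C(=O)[O-])[C@@H](C)C(=O)OC(C)(C)C.[Li+] | intermediate
15 | 1-tert-butyl 4-methyl (2R,3S)-3-allyl-3-[(2S)-2-methoxy-4-(phenylthio)butyl]-2-methylbutanedioate | C=CC[C@@](C[C@@H](CCSc1ccccc1)OC)(C(=O)OC)[C@@H](C)C(=O)OC(C)(C)C | intermediate
16 | 1-tert-butyl 4-methyl (2R,3S)-3-allyl-3-[(2S)-2-methoxy-4-(phenylsulfinyl)butyl]-2-methylbutanedioate (epimers at S) | C=CC[C@@](C[C@@H](CCS(=O)c1ccccc1)OC)(C(=O)OC)[C@@H](C)C(=O)OC(C)(C)C | intermediate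
17 | tert-butyl (2R)-2-[(1S,5S)-1-allyl-5-methoxy-2-oxo-3-(phenylsulfinyl)cyclohexyl]propanoate (epimers at C2 and S) | C=CC[C@@]1([C@@H](C)C(=O)OC(C)(C)C)C[C@H](OC)CC(S(=O)c2ccccc2)C1=O | intermediate
18 | tert-butyl (2R)-2-[(1S,5S)-1-allyl-5-methoxy-2-oxocyclohex-3-en-1-yl]propanoate | C=CC[C@@]1([C@@H](C)C(=O)OC(C)(C)C)C[C@H](OC)C=CC1=O | intermediate
19 | (2R)-2-[(1S,5S)-1-allyl-5-methoxy-2-oxocyclohex-3-en-1-yl]propanoic acid | C=CC[C@@]1([C@@H](C)C(=O)O)C[C@H](OC)C=CC1=O | intermediate
20 | 4-bromo-1,2-dimethoxybenzene | COc1ccc(Br)cc1OC | starting material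
21 | (2R)-2-[(1S,5S)-1-allyl-5-methoxy-2-oxocyclohex-3-en-1-yl]propanoyl chloride | C=CC[C@@]1([C@@H](C)C(=O)Cl)C[C@H](OC)C=CC1=O | intermediate
22 | 3,4-dimethoxyphenyllithium | [Li]c1ccc(OC)c(OC)c1 | intermediate
23 | (3,4-dimethoxyphenyl)zinc chloride | Cl[Zn]c1ccc(OC)c(OC)c1 | intermediate
24 | (4S,6S)-6-allyl-6-[(2R)-1-(3,4-dimethoxyphenyl)-1-oxopropan-2-yl]-4-methoxycyclohex-2-en-1-one | C=CC[C@@]1([C@@H](C)C(=O)c2ccc(OC)c(OC)c2)C[C@H](OC)C=CC1=O | target

**Total step count:** 12. **Longest linear sequence:** 12 steps (1 to 24). Compounds 2, 10 and 20 are bought and enter directly.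

**The three steps most likely to fail**

**Step 5 (group and face selection).**
- What may go wrong: the catalyst may not override the small intrinsic bias of the substrate, it may be mismatched with C7, or an uncatalysed background reaction may dilute its effect.
- Fallback: covalent instead of catalytic control, setting out from 6 and returning at 7.
- Acid 6 is converted with 1-chloro-N,N,2-trimethylprop-1-en-1-amine into the acid chloride F1. This acylates the enantiomer of 2-(methoxymethyl)pyrrolidine that leads to 7 (Et3N, CH2Cl2) to give the tertiary amide F2.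
- Iodine in aqueous THF at 0 °C then makes the amide oxygen the nucleophile. The iminium lactone iodide F3 is hydrolysed in the flask to 7 with release of the auxiliary, whose basic nitrogen takes up the HI and so protects the tert-butyl ester.
- Auxiliary-directed group- and face-selective iodolactonisation of diallyl amides is known chemistry, and both antipodes of the amine are sold.
- In either mode, material lost to poor selectivity can be returned to 6 with zinc dust in acetic acid, because the reductive elimination makes C6 non-stereogenic again.

**Step 7 (epoxide opening beside two esters).**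
- What may go wrong: lithiation of thioanisole without an amine additive may be incomplete, the Lewis acid may trigger participation of the C1 ester oxygen in the epoxide opening, or the organolithium may attack a carbonyl group once the lactone starts to form.
- Fallback: remove every acylating group at C1 before the carbanion arrives, setting out from 7 and returning at 14.
- Iodolactone 7 is saponified with LiOH (2 equiv) in aqueous THF. The C4 alkoxide closes the epoxide, and the lithium epoxy carboxylate F4 is obtained by evaporation and azeotropic drying.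
- The carboxylate can be attacked neither by the organolithium nor by the later alkoxide. Reagent 11 can therefore be made with DABCO as additive and used in excess at 0 °C without any Lewis acid.
- Aqueous work-up at high pH gives 14, which enters the methylation half of step 8. This path also makes step 6 and the saponification unnecessary.

**Step 12 (aryl ketone beside an enone and an allyl group).**
- What may go wrong: the activated C8 acyl group may close onto the C1 carbonyl oxygen, the acylpalladium species may insert into the pendant allyl group to form a five-membered ring, coupling at crowded C8 may be slow, or configuration at C7 may erode.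
- Fallback: chelation-driven acyl substitution without acid chloride and without palladium, setting out from 19 and returning at 24.
- Acid 19 is condensed with 2,2'-dipyridyl disulfide and PPh3 (neutral, rt) to give the S-(pyridin-2-yl) thioester F5.
- Bromide 20 and magnesium turnings in THF give (3,4-dimethoxyphenyl)magnesium bromide F6.
- One equivalent of F6 added to F5 at −78 °C should deliver 24. Magnesium chelation by the pyridyl nitrogen and the carbonyl oxygen makes the thioester far more reactive than the hindered conjugated C1 ketone, and the chelated adduct prevents a second addition.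

**Further compounds**
F1 | step 5 | tert-butyl (2R)-3-allyl-3-(chlorocarbonyl)-2-methylhex-5-enoate | C=CCC(CC=C)([C@@H](C)C(=O)OC(C)(C)C)C(=O)Cl
F2 | step 5 | tert-butyl (2R)-3-allyl-3-{[2-(methoxymethyl)pyrrolidin-1-yl]carbonyl}-2-methylhex-5-enoate (auxiliary stereochemistry not shown here or in F3) | C=CCC(CC=C)([C@@H](C)C(=O)OC(C)(C)C)C(=O)N1CCCC1COC
F3 | step 5 | 1-{(3S,5S)-3-allyl-3-[(2R)-1-tert-butoxy-1-oxopropan-2-yl]-5-(iodomethyl)dihydrofuran-2(3H)-ylidene}-2-(methoxymethyl)pyrrolidinium iodide | C=CC[C@@]1([C@@H](C)C(=O)OC(C)(C)C)C[C@@H](CI)OC1=[N+]2CCCC2COC.[I-]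
F4 | step 7 | lithium (2S)-2-allyl-2-[(2R)-1-tert-butoxy-1-oxopropan-2-yl]-3-[(2S)-oxiran-2-yl]propanoate | C=CC[C@@](C[C@H]1CO1)(C(=O)[O-])[C@@H](C)C(=O)OC(C)(C)C.[Li+]
F5 | step 12 | S-(pyridin-2-yl) (2R)-2-[(1S,5S)-1-allyl-5-methoxy-2-oxocyclohex-3-en-1-yl]propanethioate | C=CC[C@@]1([C@@H](C)C(=O)Sc2ccccn2)C[C@H](OC)C=CC1=O
F6 | step 12 | (3,4-dimethoxyphenyl)magnesium bromide | Br[Mg]c1ccc(OC)c(OC)c1
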